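## Structural features

The target is a germacranolide: a ten-membered carbocycle (C1–C10) fused through C6 and C7 to an α,β-unsaturated γ-lactone (O–C12(=O)–C11=C7). C7 is therefore a fully substituted alkene carbon common to both rings, flanked by the two oxygen-bearing ring carbons C6 (lactone oxygen) and C8 (angelate). C11 carries the acetoxymethyl carbon C13. The carbocycle also holds a ketone at C1, a methyl-bearing stereocentre at C10 next to it, and a trans trisubstituted epoxide at C4–C5 with the methyl on C4. There are five stereocentres, 4R,5R,6S,8S,10R: C4, C5 and C6 are contiguous, and C8 and C10 are 1,3-related across C9. The fragile groups are the Z-configured angelate (prone to isomerise to the tiglate), the C13 acetate (allylic, of Morita–Baylis–Hillman type), the epoxide next to the acidic γ-position C6–H of the butenolide (base would open it), and C10 once the C1 ketone exists. The real difficulty is the congested tetrasubstituted C7=C11 alkene with an oxygenated stereocentre on each side of C7, together with closing the ten-membered ring when all of this is in place. The key step uses the fact that C7 is the β-carbon of an enoate whose carbonyl C12 is cis to it: a C7 carbanion equivalent can add to a C6 aldehyde and the new alkoxide then closes the lactone by itself, while the C5 epoxide oxygen next to C6 serves as the chelating handle that sets C6.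

## Logic of the disconnections

**36 ⇒ 34.** The C1–C2 bond is cut. It is the only ring bond whose two carbons are not stereogenic, it lies next to the ketone, and cutting it turns the medium ring into a chain that ends in an acyl donor (C1 thioester) and a primary iodide (C2). The forward step must join acyl and alkyl carbon under neutral, non-basic conditions, because C10, the epoxide next to C6–H and three esters are present, and it must favour ring closure over oligomerisation.

**34 ⇒ 25.** Only heteroatom bonds are changed: C2–I back to C2–Cl, the C1 thioester back to a PMB-protected primary alcohol, the C8 angelate (from 28) and the C13 acetate back to silyl ethers. The gain is a compound in which every oxygen is inert to organomagnesium chemistry. The forward order is dictated by two demands: O8 must be acylated before C1 is oxidised (a free O8 would close a γ-lactone on C1), and the iodide must be made last because it would not survive thiol, carboxylate and oxidant.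

**25 ⇒ 22 + 7.** The C6–C7 bond and the lactone O–C12 bond are cut. This divides the molecule at its most congested carbon into two pieces of similar size, and the tetrasubstituted alkene is never formed by olefination. The forward step needs a C7 nucleophile with the ester cis to it (23), tolerance of ester, chloride and epoxide, and control of C6 by the epoxide oxygen of 7.

**22 ⇒ 19.** The C7–I and C11–C13 bonds are cut, that is an anti addition of iodide and a hydroxymethyl cation equivalent across the alkynoate. The gain is a linear alkyne; the demand is that the new C–C bond enters trans to iodine so that iodine ends cis to the ester.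

**19 ⇒ 16 ⇒ 12.** The C11–C12 bond and the alkyne carbon C11 are removed (one-carbon homologation of the aldehyde, then acylation of the acetylide), and the three oxygens are differentiated by protecting groups. The demand is that the α-silyloxy aldehyde 16 keeps its configuration.

**12 ⇒ 11 ⇒ 9 ⇒ 8.** The lactone is re-formed and the C10–CH3 bond is cut. C8 comes from the chiral pool, and C10 is set relative to it by alkylation trans to a bulky ring substituent. The demand is high trans selectivity, which the trityl group secures.

**7 ⇒ 5 ⇒ 3 ⇒ 1.** The two epoxide C–O bonds are cut (reagent-controlled epoxidation of an allylic alcohol sets C4 and C5), then the C4–CH3 and C5–C6 bonds are cut (syn carbometalation of a terminal alkyne and carboxylation). The demand is pure E geometry, which the syn addition guarantees, and a C2 substituent (chloride) that is inert until the end.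

## Other disconnections considered

**Alternative 1:** The two allylic C–O bonds (C8–O, C13–O) and the C7=C11 double bond are removed together. This leads back to the macrocyclic diene A1, an 11(13)-methylene lactone with an E C7=C8 double bond, which already contains the ring, the epoxide and the ketone. Forward, singlet oxygen (O2, tetraphenylporphyrin, visible light) would add in a [4+2] sense to the s-cis diene C8=C7–C11=C13 to give the 1,2-dioxine A2. O–O reduction and two acylations would follow.
- In its favour: one step would install both oxygens and the tetrasubstituted alkene without protecting groups, and the lactone locks the diene s-cis. On economy of the oxygenation it is better than the chosen plan.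
- Against it here: A1 is itself a strained ten-membered diene whose ring closure and C4–C6 stereochemistry remain unsolved. Its diene is conjugated with the lactone carbonyl and so a poor partner for electrophilic oxygen. Ene reactions at C6–H and C9–H and a Kornblum–DeLaMare fragmentation of A2 at C8–H would compete. The C8 configuration would rest on the facial bias of a flexible ring, whereas the chosen plan takes it from the chiral pool.
- Comparison: the step count of the whole route is not expected to be lower, because the saving is moved into the synthesis of A1.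

**Alternative 2:** The C3–C4 bond is cut, leading to the cyclopropanol alkenyl iodide A3. With Pd(OAc)2 and a bulky biaryl phosphine the cyclopropanol would open to a C3 palladium homoenolate that couples with the C4 alkenyl iodide, giving the 4,5-dehydro macrocycle A4 with the ketone already in place. Epoxidation would come last.
- In its favour: the ketone appears in the ring-closing step, so the oxidation, thioester and halide-exchange steps of the chosen plan are not needed. The E geometry is carried over from the iodide. No reducing metal is present near the acyloxy butenolide; on this point it is better than the chosen plan, and in using a palladium-catalysed closure it is its equal.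
- Against it here: the epoxide would have to be introduced on A4 with only the ring conformation to direct the face. The homoenolate can undergo β-hydride elimination to an enone. The butenolide annulation would then use an enal without the epoxide oxygen, so the element that controls C6 in the chosen plan is lost. The cyclopropanol has to be carried, protected, through the organomagnesium steps.
- Comparison: the step count is expected to be similar; the stereochemical risk moves from C6 to C4/C5.

**Alternative 3:** The C1–C10 bond is cut, leading to the aldehyde enone A5. A chiral triazolium-derived carbene would turn the C1 aldehyde into an acyl anion equivalent that adds to C10 of the C8 crotonyl ketone (intramolecular Stetter reaction), giving the ten-membered C1,C8-diketone A6 and the C10 stereocentre.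
- In its favour: the 1,4-dicarbonyl pattern is the natural retron of this reaction. C10 would be set by the catalyst, and ring and ketone are formed in one metal-free step; in directness of forming the C1 ketone it is better than the chosen plan, and in convergence its equal.
- Against it here: the acceptor is a β-methyl enone cross-conjugated with the tetrasubstituted enoate, a sluggish Stetter acceptor. Closures of ten-membered rings by this reaction have little precedent next to five- and six-membered cases. The basic carbene conditions invite benzoin and aldol paths and threaten the epoxide. Afterwards the C8 ketone must be reduced to the S alcohol in the presence of the C1 ketone, and C10 (α to C1) can epimerise during these operations.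
- Comparison: the chosen plan carries C8 and C10 unchanged from a chiral-pool lactone and forms the ketone only in the last step.

Key step: step 17

Remarks on the chemistry:
- Abbreviations: TBS = tert-butyldimethylsilyl, PMB = 4-methoxybenzyl, Tr = triphenylmethyl.
- Compound 8 is used as purchased. It is the lactone that L-glutamic acid gives on nitrous acid deamination and borane reduction, so C8 of the target stems from the amino acid.
- The descriptors of 7, 22 and 25 were re-derived from their connection tables. 7 is (2S,3R), 22 is (2Z,4S,6R) with iodine cis to the ester, and 25 has 4R,5R,6S,8S,10R in ring numbering. All agree with 36, so no structure needed correction.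
- The chloride at C2, the silyl ethers at O8 and O13 and the PMB ether at O1 are kept as the precursor design. The endgame order is fixed so that O8 is acylated before C1 is oxidised.

## Route

Step 1
Reactants: 1 but-3-yn-1-ol
Product: 3 methyl (E)-5-hydroxy-3-methylpent-2-enoate, via alkenylalane 2 (not isolated)
Conditions: AlMe3 (3 equiv), Cp2ZrCl2 (0.25 equiv), CH2Cl2, 0 °C to rt; then ClCO2Me, 0 °C to rt; aq. HCl
Reagents that add atoms: trimethylaluminium, C[Al](C)C; methyl chloroformate, COC(=O)Cl
Why: Zirconium-catalysed carboalumination (Negishi) adds methyl and aluminium syn across the terminal alkyne with aluminium at the terminus, which fixes the E geometry (future C4 methyl cis to C5); the alkenyl–aluminium bond is then acylated by the chloroformate with retention, the hydroxyl being carried as its aluminium alkoxide.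

Step 2
Reactants: 3 methyl (E)-5-hydroxy-3-methylpent-2-enoate
Product: 4 methyl (E)-5-chloro-3-methylpent-2-enoate
Conditions: PPh3, N-chlorosuccinimide, CH2Cl2, 0 °C to rt
Reagents that add atoms: N-chlorosuccinimide, O=C1CCC(=O)N1Cl
Why: Appel-type chlorination of the only hydroxyl through an alkoxyphosphonium ion under neutral conditions; the β,β-disubstituted enoate is inert, and the chloride will pass through every later organometallic step unchanged.

Step 3
Reactants: 4 methyl (E)-5-chloro-3-methylpent-2-enoate
Product: 5 (E)-5-chloro-3-methylpent-2-en-1-ol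
Conditions: iBu2AlH (2.2 equiv), CH2Cl2, −78 °C; Rochelle salt
Reagents that add atoms: none
Why: 1,2-Reduction of the enoate by the aluminium hydride at low temperature gives the allylic alcohol without conjugate reduction and without touching the primary chloride.

Step 4
Reactants: 5 (E)-5-chloro-3-methylpent-2-en-1-ol
Product: 6 [(2R,3R)-3-(2-chloroethyl)-3-methyloxiran-2-yl]methanol
Conditions: Ti(OiPr)4 (10 mol%), D-(−)-diethyl tartrate (12 mol%), t-BuOOH, 4 Å molecular sieves, CH2Cl2, −20 °C
Reagents that add atoms: tert-butyl hydroperoxide, CC(C)(C)OO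
Why: Sharpless asymmetric epoxidation of an E 3,3-disubstituted allylic alcohol (the geraniol substrate class); the D-(−)-tartrate complex delivers oxygen to the face that gives the (2R,3R) epoxide, which sets C4 and C5 by reagent control.

Step 5
Reactants: 6 [(2R,3R)-3-(2-chloroethyl)-3-methyloxiran-2-yl]methanol
Product: 7 (2S,3R)-3-(2-chloroethyl)-3-methyloxirane-2-carbaldehyde (fragment 1)
Conditions: Dess–Martin periodinane, NaHCO3, CH2Cl2, 0 °C; used at once
Reagents that add atoms: none
Why: Buffered Dess–Martin oxidation gives the epoxy aldehyde without acid or base; C5–H cannot enolise into the oxirane, so the centre is configurationally safe (the descriptor changes from R to S only because the priorities change).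

Step 6
Reactants: 8 (S)-5-(hydroxymethyl)dihydrofuran-2(3H)-one
Product: 9 (S)-5-[(trityloxy)methyl]dihydrofuran-2(3H)-one
Conditions: TrCl, pyridine, DMAP (cat.), CH2Cl2, rt
Reagents that add atoms: trityl chloride, ClC(c1ccccc1)(c1ccccc1)c1ccccc1
Why: Tritylation of the primary alcohol; the large ether is the control element for the next step.

Step 7
Reactants: 9 (S)-5-[(trityloxy)methyl]dihydrofuran-2(3H)-one
Product: 11 (3R,5S)-3-methyl-5-[(trityloxy)methyl]dihydrofuran-2(3H)-one, via lithium enolate 10 (not isolated)
Conditions: LiN(iPr)2, THF, −78 °C; MeI, −78 °C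
Reagents that add atoms: iodomethane, CI
Why: Alkylation of the lactone enolate; iodomethane approaches the face of the envelope opposite the trityloxymethyl group, so the methyl enters trans and C10 is set as R relative to the chiral-pool centre C8.

Step 8
Reactants: 11 (3R,5S)-3-methyl-5-[(trityloxy)methyl]dihydrofuran-2(3H)-one
Product: 12 (2R,4S)-2-methyl-5-(trityloxy)pentane-1,4-diol
Conditions: LiAlH4, THF, 0 °C
Reagents that add atoms: none
Why: Hydride reduction of the lactone to the 1,4-diol cleaves only the acyl–oxygen bond, so neither stereocentre is touched.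

Step 9
Reactants: 12 (2R,4S)-2-methyl-5-(trityloxy)pentane-1,4-diol
Product: 13 (2S,4R)-5-[(4-methoxybenzyl)oxy]-4-methyl-1-(trityloxy)pentan-2-ol
Conditions: NaH (1.05 equiv), PMBCl, Bu4NI (cat.), THF/DMF, −20 to 0 °C
Reagents that add atoms: 4-methoxybenzyl chloride, COc1ccc(CCl)cc1
Why: Williamson etherification with one equivalent of base; the unhindered primary alkoxide is alkylated in preference to the secondary one flanked by the trityloxymethyl group, and the minor regioisomer and bis-ether are removed by chromatography.

Step 10
Reactants: 13 (2S,4R)-5-[(4-methoxybenzyl)oxy]-4-methyl-1-(trityloxy)pentan-2-ol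
Product: 14 (2S,4R)-2-[(tert-butyldimethylsilyl)oxy]-5-[(4-methoxybenzyl)oxy]-4-methyl-1-(trityloxy)pentane
Conditions: TBSCl, imidazole, DMF, rt
Reagents that add atoms: tert-butyldimethylsilyl chloride, CC(C)(C)[Si](C)(C)Cl
Why: Silylation of the secondary alcohol (future O8); a silyl ether is chosen because it is too poor a leaving group to be expelled from the carbon next to the later C7 carbanion.

Step 11
Reactants: 14 (2S,4R)-2-[(tert-butyldimethylsilyl)oxy]-5-[(4-methoxybenzyl)oxy]-4-methyl-1-(trityloxy)pentane
Product: 15 (2S,4R)-2-[(tert-butyldimethylsilyl)oxy]-5-[(4-methoxybenzyl)oxy]-4-methylpentan-1-ol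
Conditions: CSA (cat.), MeOH/CH2Cl2, 0 °C
Reagents that add atoms: none
Why: Acid-catalysed methanolysis of the trityl ether through the stabilised trityl cation is much faster than cleavage of the hindered secondary silyl ether or of the PMB ether.

Step 12
Reactants: 15 (2S,4R)-2-[(tert-butyldimethylsilyl)oxy]-5-[(4-methoxybenzyl)oxy]-4-methylpentan-1-ol
Product: 16 (2S,4R)-2-[(tert-butyldimethylsilyl)oxy]-5-[(4-methoxybenzyl)oxy]-4-methylpentanal
Conditions: Dess–Martin periodinane, NaHCO3, CH2Cl2, 0 °C to rt
Reagents that add atoms: none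
Why: Buffered Dess–Martin oxidation gives the α-silyloxy aldehyde without a base that could epimerise C8; the aldehyde is carried on directly.

Step 13
Reactants: 16 (2S,4R)-2-[(tert-butyldimethylsilyl)oxy]-5-[(4-methoxybenzyl)oxy]-4-methylpentanal
Product: 17 (3S,5R)-1,1-dibromo-3-[(tert-butyldimethylsilyl)oxy]-6-[(4-methoxybenzyl)oxy]-5-methylhex-1-ene
Conditions: CBr4, PPh3, Et3N, CH2Cl2, 0 °C
Reagents that add atoms: carbon tetrabromide, BrC(Br)(Br)Br
Why: First stage of the Corey–Fuchs homologation (Wittig-type dibromomethylenation); the amine buffers hydrogen bromide, and no base strong enough to enolise the aldehyde is present.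

Step 14
Reactants: 17 (3S,5R)-1,1-dibromo-3-[(tert-butyldimethylsilyl)oxy]-6-[(4-methoxybenzyl)oxy]-5-methylhex-1-ene
Product: 19 methyl (4S,6R)-4-[(tert-butyldimethylsilyl)oxy]-7-[(4-methoxybenzyl)oxy]-6-methylhept-2-ynoate, via lithium acetylide 18 (not isolated)
Conditions: n-BuLi (2.1 equiv), THF, −78 °C; then ClCO2Me, −78 to 0 °C
Reagents that add atoms: methyl chloroformate, COC(=O)Cl
Why: Second stage of the Corey–Fuchs sequence: bromine–lithium exchange, α-elimination with 1,2-hydrogen shift and deprotonation give the lithium acetylide, which is acylated at carbon by the chloroformate in the same flask.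

Step 15
Reactants: 19 methyl (4S,6R)-4-[(tert-butyldimethylsilyl)oxy]-7-[(4-methoxybenzyl)oxy]-6-methylhept-2-ynoate
Product: 21 methyl (2Z,4S,6R)-4-[(tert-butyldimethylsilyl)oxy]-2-(hydroxymethyl)-3-iodo-7-[(4-methoxybenzyl)oxy]-6-methylhept-2-enoate, via magnesium iodoallenolate 20 (not isolated)
Conditions: MgI2 (1.5 equiv), CH2O (monomer from cracked paraformaldehyde), CH2Cl2, −20 to 0 °C
Reagents that add atoms: magnesium iodide, [Mg+2].[I-].[I-]; formaldehyde, C=O
Why: Tandem iodide conjugate addition–aldol (β-iodo Morita–Baylis–Hillman reaction): iodide adds to C7 of the Lewis-acid-bound alkynoate and the magnesium allenolate is trapped at C11 by formaldehyde. Under kinetic conditions the new C–C bond should enter trans to the iodide, as in the anti hydroiodination of alkynoates, which places iodine cis to the ester (Z); the low temperature is meant to prevent equilibration of the geometry.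

Step 16
Reactants: 21 methyl (2Z,4S,6R)-4-[(tert-butyldimethylsilyl)oxy]-2-(hydroxymethyl)-3-iodo-7-[(4-methoxybenzyl)oxy]-6-methylhept-2-enoate
Product: 22 methyl (2Z,4S,6R)-4-[(tert-butyldimethylsilyl)oxy]-2-{[(tert-butyldimethylsilyl)oxy]methyl}-3-iodo-7-[(4-methoxybenzyl)oxy]-6-methylhept-2-enoate (fragment 2)
Conditions: TBSCl, imidazole, CH2Cl2, 0 °C to rt
Reagents that add atoms: tert-butyldimethylsilyl chloride, CC(C)(C)[Si](C)(C)Cl
Why: Silylation of the primary allylic alcohol under mild base; the O13 silyl ether, like the one on O8, cannot be expelled by the neighbouring carbanion of the next step.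

Step 17
Reactants: 22 methyl (2Z,4S,6R)-4-[(tert-butyldimethylsilyl)oxy]-2-{[(tert-butyldimethylsilyl)oxy]methyl}-3-iodo-7-[(4-methoxybenzyl)oxy]-6-methylhept-2-enoate (fragment 2); 7 (2S,3R)-3-(2-chloroethyl)-3-methyloxirane-2-carbaldehyde (fragment 1)
Product: 25 (5S)-4-[(1S,3R)-1-[(tert-butyldimethylsilyl)oxy]-4-[(4-methoxybenzyl)oxy]-3-methylbutyl]-3-{[(tert-butyldimethylsilyl)oxy]methyl}-5-[(2R,3R)-3-(2-chloroethyl)-3-methyloxiran-2-yl]furan-2(5H)-one, via alkenylmagnesium chloride 23 (not isolated), via magnesium C6-alkoxide 24 (not isolated)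
Conditions: iPrMgCl·LiCl (1.1 equiv), THF, −40 °C; then 7 premixed with MgBr2·OEt2 (1.5 equiv) in CH2Cl2, −78 to −20 °C; then 0 °C
Reagents that add atoms: none
Why: Iodine–magnesium exchange at the ester-activated alkenyl iodide is faster at −40 °C than attack on the ester and gives 23 with retention, magnesium cis to the ester. The two silyl ethers are too poor leaving groups for β-elimination to an allene, and the primary chloride of 7 is inert. 23 adds to the aldehyde carbon of 7 and forms C6–C7. In alkoxide 24 the oxygen on C6 is held cis to C12 by the alkene, so it attacks the ester carbonyl in a 5-exo-trig acyl substitution, expels methoxide and closes the butenolide irreversibly. The new centre C6 is controlled by a Cram chelate: magnesium bridges the aldehyde oxygen and the epoxide oxygen, and the nucleophile attacks the face opposite C4 and its cis methyl, past C5–H, which gives 6S (syn to the epoxide oxygen). The closest known reaction types are the exchange of Z-β-iodo enoates with addition to aldehydes and lactonisation to butenolides, and chelation-controlled additions to α,β-epoxy aldehydes. The step needs chemoselectivity (exchange before ester attack, aldehyde before epoxide), retention of alkene geometry and chelation rather than Felkin–Anh facial control; low temperature, the Z geometry of 22 and a bidentate Lewis acid in a weakly coordinating cosolvent are meant to secure these. C4, C5, C8 and C10 are not involved.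

Step 18
Reactants: 25 the butenolide union product
Product: 26 (5S)-5-[(2R,3R)-3-(2-chloroethyl)-3-methyloxiran-2-yl]-4-[(1S,3R)-1-hydroxy-4-[(4-methoxybenzyl)oxy]-3-methylbutyl]-3-(hydroxymethyl)furan-2(5H)-one
Conditions: HF·pyridine, pyridine, THF, 0 °C to rt
Reagents that add atoms: none
Why: Fluoride-driven cleavage of both silyl ethers in a pyridine-buffered medium that should spare the epoxide; the freed O8 cannot translactonise, because attack on C12 would place the C7=C11 double bond at a bridgehead of a bicyclo[2.2.1] intermediate.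

Step 19
Reactants: 26 the C8,C13-diol
Product: 27 {(5S)-5-[(2R,3R)-3-(2-chloroethyl)-3-methyloxiran-2-yl]-4-[(1S,3R)-1-hydroxy-4-[(4-methoxybenzyl)oxy]-3-methylbutyl]-2-oxo-2,5-dihydrofuran-3-yl}methyl acetate
Conditions: Ac2O (1.1 equiv), 2,4,6-collidine, CH2Cl2, −20 °C
Reagents that add atoms: acetic anhydride, CC(=O)OC(C)=O
Why: Kinetically selective acetylation of the primary allylic alcohol over the secondary alcohol, which is hindered by the tetrasubstituted alkene; the weak hindered base does not touch C6–H.

Step 20
Reactants: 27 the C13 acetate; 28 angelic acid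
Product: 30 (1S,3R)-1-{(5S)-4-(acetoxymethyl)-5-[(2R,3R)-3-(2-chloroethyl)-3-methyloxiran-2-yl]-2-oxo-2,5-dihydrofuran-3-yl}-4-[(4-methoxybenzyl)oxy]-3-methylbutyl (Z)-2-methylbut-2-enoate, via angelic 2,4,6-trichlorobenzoic anhydride 29 (not isolated)
Conditions: 28, 2,4,6-Cl3C6H2COCl, Et3N, toluene, rt, filter; then 27, toluene, 75 °C
Reagents that add atoms: none
Why: Yamaguchi-type mixed-anhydride esterification run without a nucleophilic catalyst: the alcohol attacks the unhindered angeloyl carbonyl of 29, and leaving out the acyl-transfer catalyst suppresses the conjugate addition–elimination that turns angelates into tiglates. O-acylation leaves C8 unchanged.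

Step 21
Reactants: 30 the C8 angelate
Product: 31 (1S,3R)-1-{(5S)-4-(acetoxymethyl)-5-[(2R,3R)-3-(2-chloroethyl)-3-methyloxiran-2-yl]-2-oxo-2,5-dihydrofuran-3-yl}-4-hydroxy-3-methylbutyl (Z)-2-methylbut-2-enoate
Conditions: DDQ, CH2Cl2/pH 7 buffer, 0 °C to rt
Reagents that add atoms: none
Why: Oxidative cleavage of the PMB ether by hydride abstraction at the electron-rich benzylic position and hydrolysis; the electron-poor alkenes, the epoxide and the esters are inert to the quinone.

Step 22
Reactants: 31 the C1 alcohol
Product: 32 (2R,4S)-4-{(5S)-4-(acetoxymethyl)-5-[(2R,3R)-3-(2-chloroethyl)-3-methyloxiran-2-yl]-2-oxo-2,5-dihydrofuran-3-yl}-2-methyl-4-{[(Z)-2-methylbut-2-enoyl]oxy}butanoic acid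
Conditions: TEMPO (cat.), PhI(OAc)2, MeCN/H2O, rt
Reagents that add atoms: water, O
Why: Oxoammonium oxidation of the primary alcohol to the aldehyde and, through its hydrate, to the acid under near-neutral conditions that should not epimerise C10; O8 is already acylated, so no γ-lactone can form with C1.

Step 23
Reactants: 32 the C1 acid
Product: 33 S-ethyl (2R,4S)-4-{(5S)-4-(acetoxymethyl)-5-[(2R,3R)-3-(2-chloroethyl)-3-methyloxiran-2-yl]-2-oxo-2,5-dihydrofuran-3-yl}-2-methyl-4-{[(Z)-2-methylbut-2-enoyl]oxy}butanethioate
Conditions: EtSH, EDC·HCl, DMAP (cat.), CH2Cl2, 0 °C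
Reagents that add atoms: ethanethiol, CCS
Why: Carbodiimide (Steglich-type) thioesterification at 0 °C; the fully substituted β-carbon of the butenolide blocks conjugate attack of the thiol, and the primary chloride is too unreactive to be alkylated.

Step 24
Reactants: 33 the chloro thioester
Product: 34 S-ethyl (2R,4S)-4-{(5S)-4-(acetoxymethyl)-5-[(2R,3R)-3-(2-iodoethyl)-3-methyloxiran-2-yl]-2-oxo-2,5-dihydrofuran-3-yl}-2-methyl-4-{[(Z)-2-methylbut-2-enoyl]oxy}butanethioate
Conditions: NaI, NaHCO3, acetone, 55 °C, dark
Reagents that add atoms: sodium iodide, [Na+].[I-]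
Why: Finkelstein exchange at the primary chloride, driven by precipitation of sodium chloride; the bicarbonate buffer keeps the medium neutral so that iodide does not open the epoxide.

Step 25
Reactants: 34 the iodo thioester
Product: 36 target CNP0229937.2, (4R,5R,6S,8S,10R)-13-acetoxy-8-angeloyloxy-4,5-epoxy-1-oxogermacr-7(11)-en-6,12-olide, via alkylzinc iodide 35 (not isolated)
Conditions: Zn dust, LiCl, THF, 25 °C, decant; syringe-pump addition to PdCl2(PPh3)2 (10 mol%), toluene, 40 °C, final concentration about 1 mM
Reagents that add atoms: none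
Why: Proposed new method: zinc inserts into the primary C2–I bond to give 35, which does not react with its own thioester until zerovalent palladium (formed from PdCl2(PPh3)2 and the organozinc) adds oxidatively into the C1–S bond; transmetalation from zinc and reductive elimination then form C1–C2 and close the ten-membered ring under neutral conditions that leave C10, the epoxide and the three esters alone. The closest known reaction type is the intermolecular Fukuyama thioester–alkylzinc ketone synthesis, which has not been used to close a medium carbocycle; slow addition at high dilution is relied on to favour the unimolecular path.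

## Compound list

1 | but-3-yn-1-ol | C#CCCO | starting material
2 | dimethyl[(E)-4-(dimethylalumanyloxy)-2-methylbut-1-en-1-yl]alumane (alkenylalane) | C[Al](C)/C=C(\C)CCO[Al](C)C | intermediate
3 | methyl (E)-5-hydroxy-3-methylpent-2-enoate | COC(=O)/C=C(\C)CCO | intermediate
4 | methyl (E)-5-chloro-3-methylpent-2-enoate | COC(=O)/C=C(\C)CCCl | intermediate
5 | (E)-5-chloro-3-methylpent-2-en-1-ol | OC/C=C(\C)CCCl | intermediate
6 | [(2R,3R)-3-(2-chloroethyl)-3-methyloxiran-2-yl]methanol | OC[C@H]1O[C@]1(C)CCCl | intermediate
7 | (2S,3R)-3-(2-chloroethyl)-3-methyloxirane-2-carbaldehyde (fragment 1) | O=C[C@H]1O[C@]1(C)CCCl | intermediate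
8 | (S)-5-(hydroxymethyl)dihydrofuran-2(3H)-one | O=C1CC[C@@H](CO)O1 | starting material
9 | (S)-5-[(trityloxy)methyl]dihydrofuran-2(3H)-one | O=C1CC[C@@H](COC(c2ccccc2)(c2ccccc2)c2ccccc2)O1 | intermediate
10 | lithium (S)-5-[(trityloxy)methyl]-4,5-dihydrofuran-2-olate (lithium enolate) | [Li]OC1=CC[C@@H](COC(c2ccccc2)(c2ccccc2)c2ccccc2)O1 | intermediate
11 | (3R,5S)-3-methyl-5-[(trityloxy)methyl]dihydrofuran-2(3H)-one | C[C@@H]1C[C@@H](COC(c2ccccc2)(c2ccccc2)c2ccccc2)OC1=O | intermediate
12 | (2R,4S)-2-methyl-5-(trityloxy)pentane-1,4-diol | OC[C@H](C)C[C@H](O)COC(c1ccccc1)(c1ccccc1)c1ccccc1 | intermediate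
13 | (2S,4R)-5-[(4-methoxybenzyl)oxy]-4-methyl-1-(trityloxy)pentan-2-ol | COc1ccc(COC[C@H](C)C[C@H](O)COC(c2ccccc2)(c2ccccc2)c2ccccc2)cc1 | intermediate
14 | (2S,4R)-2-[(tert-butyldimethylsilyl)oxy]-5-[(4-methoxybenzyl)oxy]-4-methyl-1-(trityloxy)pentane | COc1ccc(COC[C@H](C)C[C@H](O[Si](C)(C)C(C)(C)C)COC(c2ccccc2)(c2ccccc2)c2ccccc2)cc1 | intermediate
15 | (2S,4R)-2-[(tert-butyldimethylsilyl)oxy]-5-[(4-methoxybenzyl)oxy]-4-methylpentan-1-ol | COc1ccc(COC[C@H](C)C[C@H](O[Si](C)(C)C(C)(C)C)CO)cc1 | intermediate
16 | (2S,4R)-2-[(tert-butyldimethylsilyl)oxy]-5-[(4-methoxybenzyl)oxy]-4-methylpentanal | COc1ccc(COC[C@H](C)C[C@H](O[Si](C)(C)C(C)(C)C)C=O)cc1 | intermediate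
17 | (3S,5R)-1,1-dibromo-3-[(tert-butyldimethylsilyl)oxy]-6-[(4-methoxybenzyl)oxy]-5-methylhex-1-ene | COc1ccc(COC[C@H](C)C[C@H](O[Si](C)(C)C(C)(C)C)C=C(Br)Br)cc1 | intermediate
18 | [(3S,5R)-3-[(tert-butyldimethylsilyl)oxy]-6-[(4-methoxybenzyl)oxy]-5-methylhex-1-yn-1-yl]lithium (lithium acetylide) | COc1ccc(COC[C@H](C)C[C@H](O[Si](C)(C)C(C)(C)C)C#C[Li])cc1 | intermediate
19 | methyl (4S,6R)-4-[(tert-butyldimethylsilyl)oxy]-7-[(4-methoxybenzyl)oxy]-6-methylhept-2-ynoate | COc1ccc(COC[C@H](C)C[C@H](O[Si](C)(C)C(C)(C)C)C#CC(=O)OC)cc1 | intermediate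
20 | magnesium iodide allenolate of 19 carrying iodine on C7 (O-bound MgI) | COC(O[Mg]I)=C=C(I)[C@@H](O[Si](C)(C)C(C)(C)C)C[C@@H](C)COCc1ccc(OC)cc1 | intermediate
21 | methyl (2Z,4S,6R)-4-[(tert-butyldimethylsilyl)oxy]-2-(hydroxymethyl)-3-iodo-7-[(4-methoxybenzyl)oxy]-6-methylhept-2-enoate | COC(=O)/C(CO)=C(\I)[C@@H](O[Si](C)(C)C(C)(C)C)C[C@@H](C)COCc1ccc(OC)cc1 | intermediate
22 | methyl (2Z,4S,6R)-4-[(tert-butyldimethylsilyl)oxy]-2-{[(tert-butyldimethylsilyl)oxy]methyl}-3-iodo-7-[(4-methoxybenzyl)oxy]-6-methylhept-2-enoate (fragment 2) | COC(=O)/C(CO[Si](C)(C)C(C)(C)C)=C(\I)[C@@H](O[Si](C)(C)C(C)(C)C)C[C@@H](C)COCc1ccc(OC)cc1 | intermediate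
23 | alkenylmagnesium chloride from 22 (MgCl on C7 in place of iodine, geometry retained) | COC(=O)/C(CO[Si](C)(C)C(C)(C)C)=C(\[Mg]Cl)[C@@H](O[Si](C)(C)C(C)(C)C)C[C@@H](C)COCc1ccc(OC)cc1 | intermediate
24 | chloromagnesium (6S)-alkoxide, the open-chain adduct of 23 and 7 | COC(=O)/C(CO[Si](C)(C)C(C)(C)C)=C(\[C@H](O[Mg]Cl)[C@H]1O[C@]1(C)CCCl)[C@@H](O[Si](C)(C)C(C)(C)C)C[C@@H](C)COCc1ccc(OC)cc1 | intermediate
25 | (5S)-4-[(1S,3R)-1-[(tert-butyldimethylsilyl)oxy]-4-[(4-methoxybenzyl)oxy]-3-methylbutyl]-3-{[(tert-butyldimethylsilyl)oxy]methyl}-5-[(2R,3R)-3-(2-chloroethyl)-3-methyloxiran-2-yl]furan-2(5H)-one | C[C@@H](COCc1ccc(OC)cc1)C[C@H](O[Si](C)(C)C(C)(C)C)C1=C(CO[Si](C)(C)C(C)(C)C)C(=O)O[C@@H]1[C@H]1O[C@]1(C)CCCl | intermediate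
26 | (5S)-5-[(2R,3R)-3-(2-chloroethyl)-3-methyloxiran-2-yl]-4-[(1S,3R)-1-hydroxy-4-[(4-methoxybenzyl)oxy]-3-methylbutyl]-3-(hydroxymethyl)furan-2(5H)-one | C[C@@H](COCc1ccc(OC)cc1)C[C@H](O)C1=C(CO)C(=O)O[C@@H]1[C@H]1O[C@]1(C)CCCl | intermediate
27 | {(5S)-5-[(2R,3R)-3-(2-chloroethyl)-3-methyloxiran-2-yl]-4-[(1S,3R)-1-hydroxy-4-[(4-methoxybenzyl)oxy]-3-methylbutyl]-2-oxo-2,5-dihydrofuran-3-yl}methyl acetate | C[C@@H](COCc1ccc(OC)cc1)C[C@H](O)C1=C(COC(C)=O)C(=O)O[C@@H]1[C@H]1O[C@]1(C)CCCl | intermediate
28 | angelic acid, (Z)-2-methylbut-2-enoic acid | C/C=C(/C)C(=O)O | starting material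
29 | (Z)-2-methylbut-2-enoic 2,4,6-trichlorobenzoic anhydride | C/C=C(/C)C(=O)OC(=O)c1c(Cl)cc(Cl)cc1Cl | intermediate
30 | (1S,3R)-1-{(5S)-4-(acetoxymethyl)-5-[(2R,3R)-3-(2-chloroethyl)-3-methyloxiran-2-yl]-2-oxo-2,5-dihydrofuran-3-yl}-4-[(4-methoxybenzyl)oxy]-3-methylbutyl (Z)-2-methylbut-2-enoate | C[C@@H](COCc1ccc(OC)cc1)C[C@H](OC(=O)/C(C)=C\C)C1=C(COC(C)=O)C(=O)O[C@@H]1[C@H]1O[C@]1(C)CCCl | intermediate
31 | (1S,3R)-1-{(5S)-4-(acetoxymethyl)-5-[(2R,3R)-3-(2-chloroethyl)-3-methyloxiran-2-yl]-2-oxo-2,5-dihydrofuran-3-yl}-4-hydroxy-3-methylbutyl (Z)-2-methylbut-2-enoate | C[C@@H](CO)C[C@H](OC(=O)/C(C)=C\C)C1=C(COC(C)=O)C(=O)O[C@@H]1[C@H]1O[C@]1(C)CCCl | intermediate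
32 | (2R,4S)-4-{(5S)-4-(acetoxymethyl)-5-[(2R,3R)-3-(2-chloroethyl)-3-methyloxiran-2-yl]-2-oxo-2,5-dihydrofuran-3-yl}-2-methyl-4-{[(Z)-2-methylbut-2-enoyl]oxy}butanoic acid | C[C@@H](C(=O)O)C[C@H](OC(=O)/C(C)=C\C)C1=C(COC(C)=O)C(=O)O[C@@H]1[C@H]1O[C@]1(C)CCCl | intermediate
33 | S-ethyl (2R,4S)-4-{(5S)-4-(acetoxymethyl)-5-[(2R,3R)-3-(2-chloroethyl)-3-methyloxiran-2-yl]-2-oxo-2,5-dihydrofuran-3-yl}-2-methyl-4-{[(Z)-2-methylbut-2-enoyl]oxy}butanethioate | C[C@@H](C(=O)SCC)C[C@H](OC(=O)/C(C)=C\C)C1=C(COC(C)=O)C(=O)O[C@@H]1[C@H]1O[C@]1(C)CCCl | intermediate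
34 | S-ethyl (2R,4S)-4-{(5S)-4-(acetoxymethyl)-5-[(2R,3R)-3-(2-iodoethyl)-3-methyloxiran-2-yl]-2-oxo-2,5-dihydrofuran-3-yl}-2-methyl-4-{[(Z)-2-methylbut-2-enoyl]oxy}butanethioate | C[C@@H](C(=O)SCC)C[C@H](OC(=O)/C(C)=C\C)C1=C(COC(C)=O)C(=O)O[C@@H]1[C@H]1O[C@]1(C)CCI | intermediate
35 | alkylzinc iodide from 34 (ZnI on C2 in place of iodine) | C[C@@H](C(=O)SCC)C[C@H](OC(=O)/C(C)=C\C)C1=C(COC(C)=O)C(=O)O[C@@H]1[C@H]1O[C@]1(C)CC[Zn]I | intermediate
36 | CNP0229937.2, (4R,5R,6S,8S,10R)-13-acetoxy-8-angeloyloxy-4,5-epoxy-1-oxogermacr-7(11)-en-6,12-olide | C/C=C(/C)C(=O)O[C@H]1C[C@@H](C)C(=O)CC[C@@]2(C)O[C@@H]2[C@H]2OC(=O)C(COC(C)=O)=C12 | target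

## Step count and least certain steps

Total step count: 25 (steps 1–5 to fragment 1, steps 6–16 to fragment 2, the union in step 17, steps 18–25 to the target). Longest linear sequence: 20 steps (8 to 36, steps 6–25).

**Step 25 (ring closure, proposed new method).**
- What may go wrong: intermolecular coupling and oligomerisation in place of ring closure; protonation of the organozinc or β-hydride elimination from the alkyl(acyl)palladium intermediate before the strained reductive elimination; reductive loss of the allylic acyloxy groups of the butenolide during zinc insertion.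
- Fallback (known chemistry): it sets out from 31. Dess–Martin oxidation gives the C1 aldehyde F1. Finkelstein exchange (NaI, acetone) gives the iodo aldehyde F2. An intramolecular alkylchromium Barbier addition (CrCl2, catalytic cobalt phthalocyanine CoC32H16N8, DMF/THF, high dilution; the Takai–Utimoto coupling of primary iodides with aldehydes, known to be chemoselective for aldehydes in the presence of esters) closes the ring to the C1 carbinol F3. Dess–Martin oxidation of F3 returns to the route at 36. No zinc, palladium or thioester is involved.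

**Step 17 (key step).**
- What may go wrong: poor facial selectivity, because the epoxide oxygen is a weak donor and THF competes for magnesium, so a Felkin–Anh approach can erode the chelation-controlled 6S outcome; opening of the epoxide by bromide from the Lewis acid.
- Fallback: it sets out from 7 and 22 and turns the order of bond formation at C6 around. Pinnick oxidation of 7 (NaClO2, NaH2PO4, 2-methyl-2-butene) gives the epoxy acid F4. 2,2'-Dipyridyl disulfide and PPh3 convert it into the S-(2-pyridyl) thioester F5. The alkenylmagnesium 23, made from 22 as in step 17, is acylated by F5 at −78 °C to the γ-keto enoate F6. Reduction of F6 with (S)-2-methyl-CBS-oxazaborolidine and catecholborane (alkenyl as the large group) is chosen to deliver hydride to the face that gives 6S; the Felkin–Anh preference that harms the aldehyde addition now also points to 6S. The hydroxy ester lactonises and the route is rejoined at 25.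

**Step 15 (iodide–formaldehyde addition).**
- What may go wrong: sluggish iodide addition to the hindered β-carbon; delivery of formaldehyde on the iodine side of the allenolate (steric approach control against the branched C8 substituent), which would give the geometric isomer that cannot lactonise; loss of the PMB ether to the Lewis-acidic iodide.
- Fallback: it sets out from 19. Stannylcupration with Me3SnCu·SMe2 in THF, equilibrated at −48 °C so that the very large stannyl group ends cis to the ester, followed by trapping with formaldehyde, gives the stannane F7. Iododestannylation (I2, CH2Cl2, 0 °C, retention) returns to the route at 21.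

**Step 20 (angeloylation).**
- What may go wrong: slow acylation of the hindered secondary alcohol at C8; isomerisation of the angelate to the tiglate during prolonged heating; base-induced damage at C6–H.
- Fallback: it sets out from 27. Carbodiimide esterification with 2-[bis(2-methylphenoxy)phosphoryl]propanoic acid gives the phosphonate ester F8. An Ando-type Z-selective Horner–Wadsworth–Emmons reaction of F8 with acetaldehyde (NaI, DBU, THF, −78 to 0 °C) builds the Z-2-methylbut-2-enoate on the molecule and returns to the route at 30.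

## Further compounds

F1 | step 25 | (1S,3R)-1-{(5S)-4-(acetoxymethyl)-5-[(2R,3R)-3-(2-chloroethyl)-3-methyloxiran-2-yl]-2-oxo-2,5-dihydrofuran-3-yl}-3-methyl-4-oxobutyl (Z)-2-methylbut-2-enoate | C[C@@H](C=O)C[C@H](OC(=O)/C(C)=C\C)C1=C(COC(C)=O)C(=O)O[C@@H]1[C@H]1O[C@]1(C)CCCl
F2 | step 25 | (1S,3R)-1-{(5S)-4-(acetoxymethyl)-5-[(2R,3R)-3-(2-iodoethyl)-3-methyloxiran-2-yl]-2-oxo-2,5-dihydrofuran-3-yl}-3-methyl-4-oxobutyl (Z)-2-methylbut-2-enoate | C[C@@H](C=O)C[C@H](OC(=O)/C(C)=C\C)C1=C(COC(C)=O)C(=O)O[C@@H]1[C@H]1O[C@]1(C)CCI
F3 | step 25 | (4R,5R,6S,8S,10R)-13-acetoxy-8-angeloyloxy-4,5-epoxy-1-hydroxygermacr-7(11)-en-6,12-olide (either configuration at C1) | C/C=C(/C)C(=O)O[C@H]1C[C@@H](C)C(O)CC[C@@]2(C)O[C@@H]2[C@H]2OC(=O)C(COC(C)=O)=C12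
F4 | step 17 | (2S,3R)-3-(2-chloroethyl)-3-methyloxirane-2-carboxylic acid | OC(=O)[C@H]1O[C@]1(C)CCCl
F5 | step 17 | S-(pyridin-2-yl) (2S,3R)-3-(2-chloroethyl)-3-methyloxirane-2-carbothioate | O=C(Sc1ccccn1)[C@H]1O[C@]1(C)CCCl
F6 | step 17 | methyl (2Z,4S,6R)-4-[(tert-butyldimethylsilyl)oxy]-2-{[(tert-butyldimethylsilyl)oxy]methyl}-3-{[(2S,3R)-3-(2-chloroethyl)-3-methyloxiran-2-yl]carbonyl}-7-[(4-methoxybenzyl)oxy]-6-methylhept-2-enoate | COC(=O)/C(CO[Si](C)(C)C(C)(C)C)=C(\C(=O)[C@H]1O[C@]1(C)CCCl)[C@@H](O[Si](C)(C)C(C)(C)C)C[C@@H](C)COCc1ccc(OC)cc1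
F7 | step 15 | methyl (2Z,4S,6R)-4-[(tert-butyldimethylsilyl)oxy]-2-(hydroxymethyl)-7-[(4-methoxybenzyl)oxy]-6-methyl-3-(trimethylstannyl)hept-2-enoate | COC(=O)/C(CO)=C(\[Sn](C)(C)C)[C@@H](O[Si](C)(C)C(C)(C)C)C[C@@H](C)COCc1ccc(OC)cc1
F8 | step 20 | (1S,3R)-1-{(5S)-4-(acetoxymethyl)-5-[(2R,3R)-3-(2-chloroethyl)-3-methyloxiran-2-yl]-2-oxo-2,5-dihydrofuran-3-yl}-4-[(4-methoxybenzyl)oxy]-3-methylbutyl 2-[bis(2-methylphenoxy)phosphoryl]propanoate | C[C@@H](COCc1ccc(OC)cc1)C[C@H](OC(=O)C(C)P(=O)(Oc1ccccc1C)Oc1ccccc1C)C1=C(COC(C)=O)C(=O)O[C@@H]1[C@H]1O[C@]1(C)CCCl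
A1 | alternative 1 | (4R,5R,6S,10R)-4,5-epoxy-1-oxogermacra-7(8)E,11(13)-dien-6,12-olide (s-cis diene) | O=C1CC[C@@]2(C)O[C@@H]2[C@H]2OC(=O)C(=C)/C2=C\C[C@H]1C
A2 | alternative 1 | C8,C13-endoperoxide (1,2-dioxine) fused to the butenolide | O3[C@H]1C[C@@H](C)C(=O)CC[C@@]2(C)O[C@@H]2[C@H]2OC(=O)C(CO3)=C12
A3 | alternative 2 | seco compound with a C1 cyclopropanol and an (E)-C4 alkenyl iodide | C/C=C(/C)C(=O)O[C@@H](C[C@@H](C)C1(O)CC1)C1=C(COC(C)=O)C(=O)O[C@@H]1/C=C(\C)I
A4 | alternative 2 | 4,5-dehydro macrocycle with the E-alkene | C/C=C(/C)C(=O)O[C@H]1C[C@@H](C)C(=O)CC/C(C)=C/[C@H]2OC(=O)C(COC(C)=O)=C12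
A5 | alternative 3 | seco aldehyde with the C8 (E)-crotonyl ketone and the unlactonised enoate | O=CCC[C@@]1(C)O[C@@H]1[C@@H](O[Si](C)(C)C(C)(C)C)/C(C(=O)/C=C/C)=C(/COC(C)=O)C(=O)OC
A6 | alternative 3 | ten-membered C1,C8-diketone with the enoate not yet lactonised | O=C1C[C@@H](C)C(=O)CC[C@@]2(C)O[C@@H]2[C@@H](O[Si](C)(C)C(C)(C)C)/C1=C(/COC(C)=O)C(=O)OC
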